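**Retrosynthetic overview**
- The target comes from its TBS ether, whose spiro N,O-ketal (the only stereocentre) is closed last by a chiral phosphoric acid from a racemic 3-aryl-3-hydroxyisoindolinone.
- That hydroxylactam comes from a late union of two similar-sized halves: an ortho-metalated 3-methoxybenzamide and a strained peri-naphtholactone as acyl donor; the isoindolinone ring closes in the same operation.
- The benzamide half comes from 3-bromophenol, CO2 and 2-aminoethanol, with ortho-iodination at the doubly activated C2.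
- The naphtholactone comes from an 8-bromo-1-naphthol and CO2; the naphthalene is built by Heck reaction and benzannulation from 4-bromophenol and 3-methylbut-3-enoic acid.
- Ring order: naphthalene, then peri-lactone, then isoindolinone (at the coupling), then the spiro-furan ring.

Assumption: the target SMILES corresponds to (S) at the spiro carbon; the sense of induction of the phosphoric acid in step 13 cannot be predicted, so the TRIP enantiomer that gives the (S)-spirocycle is chosen by trial.

**Route**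

Step 1
Reactants: 1 3-bromophenol
Product: 2 3-bromoanisole
Conditions: MeI, K2CO3, acetone, reflux
Reagents that add atoms: iodomethane, CI
Why: Williamson ether synthesis; the phenoxide is methylated cleanly and the aryl bromide is untouched.

Step 2
Reactants: 2 3-bromoanisole
Product: 4 3-methoxybenzoic acid, via (3-methoxyphenyl)magnesium bromide 3 (not isolated)
Conditions: Mg, cat. I2, THF, reflux; CO2, -20 °C; 2 M HCl
Reagents that add atoms: carbon dioxide, O=C=O
Why: Grignard formation and carboxylation give the benzoic acid directly.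

Step 3
Reactants: 5 2-aminoethanol
Product: 6 2-[(tert-butyldimethylsilyl)oxy]ethan-1-amine
Conditions: TBSCl, imidazole, CH2Cl2, 0 °C to rt
Reagents that add atoms: tert-butyldimethylsilyl chloride, CC(C)(C)[Si](C)(C)Cl
Why: Silyl protection is O-selective because any N–Si bond is cleaved on aqueous work-up.

Step 4
Reactants: 4 3-methoxybenzoic acid; 6 2-[(tert-butyldimethylsilyl)oxy]ethan-1-amine
Product: 8 N-[2-(tert-butyldimethylsilyloxy)ethyl]-3-methoxybenzamide, via 3-methoxybenzoyl chloride 7 (not isolated)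
Conditions: SOCl2, cat. DMF, toluene, 70 °C, evaporate; then 6, Et3N, CH2Cl2, 0 °C to rt
Reagents that add atoms: none
Why: Schotten–Baumann-type acylation of the primary amine by the acid chloride; Et3N protects the silyl ether from HCl.

Step 5
Reactants: 8 N-[2-(tert-butyldimethylsilyloxy)ethyl]-3-methoxybenzamide
Product: 10 2-iodo-3-methoxy-N-[2-(tert-butyldimethylsilyloxy)ethyl]benzamide, via N,2-dilithiated benzamide 9 (not isolated)
Conditions: s-BuLi (2.3 equiv), TMEDA, THF, -78 °C; I2, -78 to 0 °C; aq. Na2S2O3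
Reagents that add atoms: iodine, II
Why: Directed ortho-metalation of the N-lithio amide occurs at C2, the site activated by both the amide and the methoxy group, and iodine traps the aryllithium.

Step 6
Reactants: 11 4-bromophenol
Product: 12 1-(benzyloxy)-4-bromobenzene
Conditions: BnBr, K2CO3, acetone, reflux
Reagents that add atoms: benzyl bromide, BrCc1ccccc1
Why: Williamson benzylation; the benzyl ether survives every later step up to the hydrogenolysis.

Step 7
Reactants: 12 1-(benzyloxy)-4-bromobenzene; 13 3-methylbut-3-enoic acid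
Product: 14 (E)-4-[4-(benzyloxy)phenyl]-3-methylbut-3-enoic acid (carried on together with its double-bond isomers)
Conditions: Pd2(dba)3 (1.5 mol%), [HP(t-Bu)3]BF4 (6 mol%), Cy2NMe (2.5 equiv), dioxane, 90 °C; acidic work-up
Reagents that add atoms: none
Why: Mizoroki–Heck arylation at the terminal CH2 of the 1,1-disubstituted alkene gives the aryl–C4 skeleton; all β-hydride-elimination isomers converge in step 8.

Step 8
Reactants: 14 (E)-4-[4-(benzyloxy)phenyl]-3-methylbut-3-enoic acid
Product: 17 7-(benzyloxy)-3-methylnaphthalen-1-yl acetate, via mixed acetic anhydride 15 (not isolated), via 7-(benzyloxy)-3-methylnaphthalen-1-ol 16 (not isolated)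
Conditions: Ac2O, NaOAc, 140 °C
Reagents that add atoms: acetic anhydride, CC(=O)OC(C)=O
Why: Classical Ac2O/NaOAc benzannulation: the mixed anhydride gives an aryl vinylketene (alkene isomers equilibrate through the dienolate), 6π-electrocyclisation and tautomerisation give the 1-naphthol, which is acetylated in situ.

Step 9
Reactants: 17 7-(benzyloxy)-3-methylnaphthalen-1-yl acetate
Product: 19 7-(benzyloxy)-8-bromo-3-methylnaphthalen-1-ol, via 7-(benzyloxy)-8-bromo-3-methylnaphthalen-1-yl acetate 18 (not isolated)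
Conditions: NBS (1.0 equiv), MeCN, 0 °C; then 7 M NH3 in MeOH, rt
Reagents that add atoms: N-bromosuccinimide, O=C1CCC(=O)N1Br
Why: Electrophilic bromination goes to C8, the α-position ortho to the strongly activating benzyloxy group, because the acetoxy ring is much less activated; ammonolysis then frees the peri-naphthol.

Step 10
Reactants: 19 7-(benzyloxy)-8-bromo-3-methylnaphthalen-1-ol
Product: 22 3-(benzyloxy)-7-methyl-2H-naphtho[1,8-bc]furan-2-one (the peri-lactone of acid 21), via lithium 7-(benzyloxy)-8-lithio-3-methylnaphthalen-1-olate 20 (not isolated), via 2-(benzyloxy)-8-hydroxy-6-methyl-1-naphthoic acid 21 (not isolated)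
Conditions: n-BuLi (2.2 equiv), THF, -78 °C; CO2; 2 M HCl, rt to 40 °C
Reagents that add atoms: carbon dioxide, O=C=O
Why: Deprotonation then bromine–lithium exchange and carboxylation give the peri-hydroxy acid, which lactonises on acidification.

Step 11
Reactants: 10 2-iodo-3-methoxy-N-[2-(tert-butyldimethylsilyloxy)ethyl]benzamide; 22 3-(benzyloxy)-7-methyl-2H-naphtho[1,8-bc]furan-2-one
Product: 25 racemic 3-[2-(benzyloxy)-8-hydroxy-6-methylnaphthalen-1-yl]-2-[2-(tert-butyldimethylsilyloxy)ethyl]-3-hydroxy-4-methoxyisoindolin-1-one, via N,2-dimagnesiated benzamide 23 (not isolated), via ring-opened keto amide 24 (not isolated)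
Conditions: 10 (1.15 equiv), MeMgCl, THF, -30 °C; i-PrMgCl·LiCl, -30 °C; then 22, -30 °C to rt; aq. NH4Cl; chromatography on Et3N-deactivated silica
Reagents that add atoms: none
Why: Iodine–magnesium exchange on the N-deprotonated amide gives an aryl Grignard that opens the strained aryl lactone by nucleophilic acyl substitution; the hindered ketone is trapped by the amide nitrogen as the hydroxylactam, which prevents a second addition.

Step 12
Reactants: 25 racemic benzyl-protected hydroxylactam
Product: 26 racemic 3-(2,8-dihydroxy-6-methylnaphthalen-1-yl)-2-[2-(tert-butyldimethylsilyloxy)ethyl]-3-hydroxy-4-methoxyisoindolin-1-one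
Conditions: H2 (1 atm), 10% Pd/C, EtOAc, rt
Reagents that add atoms: none
Why: Neutral hydrogenolysis cleaves the aryl benzyl ether quickly and leaves the silyl ether and the tertiary hydroxylactam intact.

Step 13
Reactants: 26 racemic dihydroxynaphthyl hydroxylactam
Product: 28 (S)-2-[2-(tert-butyldimethylsilyloxy)ethyl]-3'-hydroxy-7-methoxy-7'-methyl-2'H-spiro[isoindoline-1,2'-naphtho[1,8-bc]furan]-3-one, via ortho-quinone methide 27 (not isolated)
Conditions: TRIP (10 mol%, enantiomer as required for 28), 5 Å MS, toluene, -20 °C; filter through basic alumina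
Reagents that add atoms: none
Why: The chiral phosphoric acid dehydrates the hydroxylactam to a planar ortho-quinone methide (N-acyliminium equivalent) bound in its chiral pocket, and the peri-OH closes the five-membered ring by face-selective intramolecular oxa-Michael addition, setting the spiro centre as (S); the side-chain oxygen is silylated so it cannot compete.

Step 14
Reactants: 28 (S)-spiro silyl ether
Product: 29 (S)-3'-hydroxy-2-(2-hydroxyethyl)-7-methoxy-7'-methyl-2'H-spiro[isoindoline-1,2'-naphtho[1,8-bc]furan]-3-one (target)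
Conditions: TBAF, AcOH (1:1, 1.5 equiv), THF, 0 °C to rt
Reagents that add atoms: none
Why: Acetic-acid-buffered fluoride desilylation removes the primary TBS ether without the acid or base that could reopen the N,O-ketal, so the spiro configuration is kept.

**Compound list**
1 | 3-bromophenol | Oc1cccc(Br)c1 | starting material
2 | 3-bromoanisole | COc1cccc(Br)c1 | intermediate
3 | (3-methoxyphenyl)magnesium bromide | COc1cccc([Mg]Br)c1 | intermediate
4 | 3-methoxybenzoic acid | COc1cccc(C(=O)O)c1 | intermediate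
5 | 2-aminoethanol | NCCO | starting material
6 | 2-[(tert-butyldimethylsilyl)oxy]ethan-1-amine | NCCO[Si](C)(C)C(C)(C)C | intermediate
7 | 3-methoxybenzoyl chloride | COc1cccc(C(=O)Cl)c1 | intermediate
8 | N-[2-(tert-butyldimethylsilyloxy)ethyl]-3-methoxybenzamide | COc1cccc(C(=O)NCCO[Si](C)(C)C(C)(C)C)c1 | intermediate
9 | N,2-dilithiated N-[2-(tert-butyldimethylsilyloxy)ethyl]-3-methoxybenzamide | COc1cccc(C(=O)N([Li])CCO[Si](C)(C)C(C)(C)C)c1[Li] | intermediate
10 | 2-iodo-3-methoxy-N-[2-(tert-butyldimethylsilyloxy)ethyl]benzamide | COc1cccc(C(=O)NCCO[Si](C)(C)C(C)(C)C)c1I | intermediate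
11 | 4-bromophenol | Oc1ccc(Br)cc1 | starting material
12 | 1-(benzyloxy)-4-bromobenzene | Brc1ccc(OCc2ccccc2)cc1 | intermediate
13 | 3-methylbut-3-enoic acid | C=C(C)CC(=O)O | starting material
14 | (E)-4-[4-(benzyloxy)phenyl]-3-methylbut-3-enoic acid | OC(=O)C/C(C)=C/c1ccc(OCc2ccccc2)cc1 | intermediate
15 | acetic (E)-4-[4-(benzyloxy)phenyl]-3-methylbut-3-enoic anhydride | CC(=O)OC(=O)C/C(C)=C/c1ccc(OCc2ccccc2)cc1 | intermediate
16 | 7-(benzyloxy)-3-methylnaphthalen-1-ol | Cc1cc(O)c2cc(OCc3ccccc3)ccc2c1 | intermediate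
17 | 7-(benzyloxy)-3-methylnaphthalen-1-yl acetate | CC(=O)Oc1cc(C)cc2ccc(OCc3ccccc3)cc12 | intermediate
18 | 7-(benzyloxy)-8-bromo-3-methylnaphthalen-1-yl acetate | CC(=O)Oc1cc(C)cc2ccc(OCc3ccccc3)c(Br)c12 | intermediate
19 | 7-(benzyloxy)-8-bromo-3-methylnaphthalen-1-ol | Cc1cc(O)c2c(Br)c(OCc3ccccc3)ccc2c1 | intermediate
20 | lithium 7-(benzyloxy)-8-lithio-3-methylnaphthalen-1-olate | Cc1cc(O[Li])c2c([Li])c(OCc3ccccc3)ccc2c1 | intermediate
21 | 2-(benzyloxy)-8-hydroxy-6-methyl-1-naphthoic acid | Cc1cc(O)c2c(C(=O)O)c(OCc3ccccc3)ccc2c1 | intermediate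
22 | 3-(benzyloxy)-7-methyl-2H-naphtho[1,8-bc]furan-2-one | O=C1Oc2cc(C)cc3ccc(OCc4ccccc4)c1c23 | intermediate
23 | N,2-bis(chloromagnesio) N-[2-(tert-butyldimethylsilyloxy)ethyl]-3-methoxybenzamide | COc1cccc(C(=O)N([Mg]Cl)CCO[Si](C)(C)C(C)(C)C)c1[Mg]Cl | intermediate
24 | 2-[2-(benzyloxy)-8-hydroxy-6-methyl-1-naphthoyl]-N-[2-(tert-butyldimethylsilyloxy)ethyl]-3-methoxybenzamide (formed as its magnesium salt) | COc1cccc(C(=O)NCCO[Si](C)(C)C(C)(C)C)c1C(=O)c1c(OCc2ccccc2)ccc2cc(C)cc(O)c12 | intermediate
25 | racemic 3-[2-(benzyloxy)-8-hydroxy-6-methylnaphthalen-1-yl]-2-[2-(tert-butyldimethylsilyloxy)ethyl]-3-hydroxy-4-methoxyisoindolin-1-one | COc1cccc2c1C(O)(c1c(OCc3ccccc3)ccc3cc(C)cc(O)c13)N(CCO[Si](C)(C)C(C)(C)C)C2=O | intermediate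
26 | racemic 3-(2,8-dihydroxy-6-methylnaphthalen-1-yl)-2-[2-(tert-butyldimethylsilyloxy)ethyl]-3-hydroxy-4-methoxyisoindolin-1-one | COc1cccc2c1C(O)(c1c(O)ccc3cc(C)cc(O)c13)N(CCO[Si](C)(C)C(C)(C)C)C2=O | intermediate
27 | ortho-quinone methide: 2-[2-(tert-butyldimethylsilyloxy)ethyl]-3-(8-hydroxy-6-methyl-2-oxonaphthalen-1(2H)-ylidene)-4-methoxyisoindolin-1-one | COc1cccc2c1C(=C1C(=O)C=Cc3cc(C)cc(O)c13)N(CCO[Si](C)(C)C(C)(C)C)C2=O | intermediate
28 | (S)-2-[2-(tert-butyldimethylsilyloxy)ethyl]-3'-hydroxy-7-methoxy-7'-methyl-2'H-spiro[isoindoline-1,2'-naphtho[1,8-bc]furan]-3-one | COc1cccc2c1[C@]1(Oc3cc(C)cc4ccc(O)c1c34)N(CCO[Si](C)(C)C(C)(C)C)C2=O | intermediate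
29 | (S)-3'-hydroxy-2-(2-hydroxyethyl)-7-methoxy-7'-methyl-2'H-spiro[isoindoline-1,2'-naphtho[1,8-bc]furan]-3-one | COc1cccc2c1[C@]1(Oc3cc(C)cc4ccc(O)c1c34)N(CCO)C2=O | target

**Totals**
Total step count: 14. Longest linear sequence: 9 (steps 6–10, then 11–14, from 4-bromophenol); steps 1–5 run in parallel.

**Steps most likely to fail, with fallbacks**

Step 7 (Heck reaction of an electron-rich aryl bromide with a 1,1-disubstituted alkenoic acid; the alkene may isomerise to the unreactive conjugated acid). The fallback sets out from 12 and builds the side chain from a ketone instead. Palladium-catalysed mono-α-arylation of acetone (Pd/Mor-DalPhos, Cs2CO3) gives 1-[4-(benzyloxy)phenyl]propan-2-one F1. Horner–Wadsworth–Emmons olefination with triethyl phosphonoacetate and NaH gives ethyl 4-[4-(benzyloxy)phenyl]-3-methylbut-2-enoate F2 as an E/Z mixture. Saponification with LiOH gives 4-[4-(benzyloxy)phenyl]-3-methylbut-2-enoic acid F3. Under the step 8 conditions F3 forms the same vinylketene by γ-deprotonation, and the route is rejoined at 17.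

Step 11 (addition of a di-ortho-substituted aryl Grignard to the hindered lactone carbonyl). The fallback sets out from 19 and uses an aldehyde electrophile followed by oxidation. Benzylation (BnBr, K2CO3) gives 1,7-bis(benzyloxy)-8-bromo-3-methylnaphthalene F4. Bromine–lithium exchange and DMF give 2,8-bis(benzyloxy)-6-methyl-1-naphthaldehyde F5. Addition of the arylmagnesium 23 made from 10 gives the diarylmethanol 2-{[2,8-bis(benzyloxy)-6-methylnaphthalen-1-yl](hydroxy)methyl}-N-[2-(tert-butyldimethylsilyloxy)ethyl]-3-methoxybenzamide F6. Dess–Martin oxidation gives the ketone, which closes to 3-[2,8-bis(benzyloxy)-6-methylnaphthalen-1-yl]-2-[2-(tert-butyldimethylsilyloxy)ethyl]-3-hydroxy-4-methoxyisoindolin-1-one F7. Hydrogenolysis of both benzyl ethers (H2, Pd/C, EtOAc) rejoins the route at 26.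

Step 13 (enantioselectivity of the spiroketalisation; an uncatalysed racemic background closure is possible). The fallback sets out from 26 and replaces asymmetric catalysis by resolution. Cyclisation with an achiral acid (diphenyl phosphate, toluene, rt) gives racemic 2-[2-(tert-butyldimethylsilyloxy)ethyl]-3'-hydroxy-7-methoxy-7'-methyl-2'H-spiro[isoindoline-1,2'-naphtho[1,8-bc]furan]-3-one F8. Preparative chiral SFC on an amylose phase separates the (S)-enantiomer, which rejoins the route at 28; the (R)-enantiomer is re-equilibrated with the same acid and recycled.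

**Further compounds**
F1 | step 7 | 1-[4-(benzyloxy)phenyl]propan-2-one | CC(=O)Cc1ccc(OCc2ccccc2)cc1
F2 | step 7 | ethyl 4-[4-(benzyloxy)phenyl]-3-methylbut-2-enoate (E/Z mixture) | CCOC(=O)C=C(C)Cc1ccc(OCc2ccccc2)cc1
F3 | step 7 | 4-[4-(benzyloxy)phenyl]-3-methylbut-2-enoic acid (E/Z mixture) | OC(=O)C=C(C)Cc1ccc(OCc2ccccc2)cc1
F4 | step 11 | 1,7-bis(benzyloxy)-8-bromo-3-methylnaphthalene | Cc1cc(OCc2ccccc2)c2c(Br)c(OCc3ccccc3)ccc2c1
F5 | step 11 | 2,8-bis(benzyloxy)-6-methyl-1-naphthaldehyde | Cc1cc(OCc2ccccc2)c2c(C=O)c(OCc3ccccc3)ccc2c1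
F6 | step 11 | racemic 2-{[2,8-bis(benzyloxy)-6-methylnaphthalen-1-yl](hydroxy)methyl}-N-[2-(tert-butyldimethylsilyloxy)ethyl]-3-methoxybenzamide | COc1cccc(C(=O)NCCO[Si](C)(C)C(C)(C)C)c1C(O)c1c(OCc2ccccc2)ccc2cc(C)cc(OCc3ccccc3)c12
F7 | step 11 | racemic 3-[2,8-bis(benzyloxy)-6-methylnaphthalen-1-yl]-2-[2-(tert-butyldimethylsilyloxy)ethyl]-3-hydroxy-4-methoxyisoindolin-1-one | COc1cccc2c1C(O)(c1c(OCc3ccccc3)ccc3cc(C)cc(OCc4ccccc4)c13)N(CCO[Si](C)(C)C(C)(C)C)C2=O
F8 | step 13 | racemic 2-[2-(tert-butyldimethylsilyloxy)ethyl]-3'-hydroxy-7-methoxy-7'-methyl-2'H-spiro[isoindoline-1,2'-naphtho[1,8-bc]furan]-3-one | COc1cccc2c1C1(Oc3cc(C)cc4ccc(O)c1c34)N(CCO[Si](C)(C)C(C)(C)C)C2=O
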